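**Retrosynthetic overview**
- The target comes from the (2S)-flavanone 4'-O-MOM ether by a final mild acidic MOM removal.
- The pyranone C ring is the only ring formed (A and B rings are bought as arenes). It is closed last by an intramolecular Mitsunobu O-alkylation that inverts an (R)-benzylic carbinol; the A ring is symmetric, so either ortho-OH gives the same product.
- The (R)-β-hydroxy ketone comes from Ru/TsDPEN transfer hydrogenation of a 1,3-diketone at its unhindered B-ring carbonyl.
- The 1,3-diketone comes from an intermolecular crossed Claisen condensation (the C2–C3 bond) between an A-ring methyl ketone enolate and MOM-protected methyl vanillate.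
- The A-ring ketone comes from 2',6'-dihydroxy-4'-methoxyacetophenone by O-allylation, double Claisen rearrangement and cross-metathesis (prenyl groups), then O-allyl protection.

Assumption: 2',6'-dihydroxy-4'-methoxyacetophenone and methyl vanillate are bought; allyl bromide, MOMCl and 2-methyl-2-butene are treated as reagents and are not numbered.

**Step 1**
Reactants: 1 1-(2,6-dihydroxy-4-methoxyphenyl)ethan-1-one
Product: 3 1-[2,6-bis(allyloxy)-4-methoxyphenyl]ethan-1-one, via mono-allyl ether 2 (not isolated)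
Conditions: allyl bromide (2.5 equiv), K2CO3, DMF, 60 °C
Reagents that add atoms: allyl bromide, C=CCBr
Why: Williamson O-allylation of both phenoxides in a polar aprotic solvent, with mild heating to alkylate the second, carbonyl-chelated OH; no stereocenter is formed.

**Step 2**
Reactants: 3 1-[2,6-bis(allyloxy)-4-methoxyphenyl]ethan-1-one
Product: 5 1-(3,5-diallyl-2,6-dihydroxy-4-methoxyphenyl)ethan-1-one, via mono-Claisen phenol 4 (not isolated)
Conditions: PhNEt2, 200 °C, sealed tube, Ar
Reagents that add atoms: none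
Why: Two successive aromatic Claisen [3,3] rearrangements deliver each allyl group to its only free ortho position (C3, C5), the acetyl group blocking the other, and tautomerisation restores the chelated phenols.

**Step 3**
Reactants: 5 1-(3,5-diallyl-2,6-dihydroxy-4-methoxyphenyl)ethan-1-one
Product: 7 1-[2,6-dihydroxy-4-methoxy-3,5-bis(3-methylbut-2-en-1-yl)phenyl]ethan-1-one, via mono-prenyl ketone 6 (not isolated)
Conditions: Grubbs II (5 mol%), 2-methyl-2-butene (large excess), CH2Cl2, 40 °C
Reagents that add atoms: 2-methyl-2-butene, CC=C(C)C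
Why: Olefin cross-metathesis of the terminal allyl groups with excess 2-methyl-2-butene gives the prenyl groups, driven by loss of propene and tolerant of free phenols and the ketone.

**Step 4**
Reactants: 7 1-[2,6-dihydroxy-4-methoxy-3,5-bis(3-methylbut-2-en-1-yl)phenyl]ethan-1-one
Product: 9 1-[2,6-bis(allyloxy)-4-methoxy-3,5-bis(3-methylbut-2-en-1-yl)phenyl]ethan-1-one, via mono-allyl ether 8 (not isolated)
Conditions: allyl bromide (3 equiv), Cs2CO3, DMF, 50 °C
Reagents that add atoms: allyl bromide, C=CCBr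
Why: Williamson O-allylation on a fully substituted ring (no C-alkylation possible) installs phenol protection that survives NaH and Ru–H and is later removed by neutral Pd(0) chemistry.

**Step 5**
Reactants: 10 methyl 4-hydroxy-3-methoxybenzoate (methyl vanillate)
Product: 11 methyl 3-methoxy-4-(methoxymethoxy)benzoate
Conditions: MOMCl, i-Pr2NEt, CH2Cl2, 0 °C → rt
Reagents that add atoms: chloromethyl methyl ether, COCCl
Why: MOM protection (O-alkylation of the phenol by the α-chloro ether) gives a base-stable acetal that is removed by mild acid at the end.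

**Step 6 (key C–C bond)**
Reactants: 9 1-[2,6-bis(allyloxy)-4-methoxy-3,5-bis(3-methylbut-2-en-1-yl)phenyl]ethan-1-one; 11 methyl 3-methoxy-4-(methoxymethoxy)benzoate
Product: 12 1-[2,6-bis(allyloxy)-4-methoxy-3,5-bis(3-methylbut-2-en-1-yl)phenyl]-3-[3-methoxy-4-(methoxymethoxy)phenyl]propane-1,3-dione (largely enolised)
Conditions: NaH (3 equiv), THF, reflux; AcOH quench, 0 °C
Reagents that add atoms: none
Why: Intermolecular crossed Claisen condensation in which the methyl ketone enolate (its di-ortho-substituted carbonyl cannot self-condense) is acylated by the non-enolisable ester, driven by irreversible deprotonation of the β-diketone; this forms the future C2–C3 bond.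

**Step 7**
Reactants: 12 the 1,3-diketone
Product: 13 (3R)-1-[2,6-bis(allyloxy)-4-methoxy-3,5-bis(3-methylbut-2-en-1-yl)phenyl]-3-hydroxy-3-[3-methoxy-4-(methoxymethoxy)phenyl]propan-1-one
Conditions: RuCl[(R,R)-TsDPEN](p-cymene) (3 mol%), HCO2H/Et3N (5:2), DMF, 40 °C
Reagents that add atoms: none
Why: Noyori–Ikariya asymmetric transfer hydrogenation reduces only the unhindered aryl ketone next to the B ring (the di-ortho-substituted A-ring carbonyl is inert), and the (R,R)-catalyst gives the (R)-carbinol in the same sense as acetophenone → (R)-1-phenylethanol; alkenes, allyl ethers and MOM are untouched.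

**Step 8**
Reactants: 13 the (3R)-β-hydroxy ketone bis(allyl ether)
Product: 15 (3R)-1-[2,6-dihydroxy-4-methoxy-3,5-bis(3-methylbut-2-en-1-yl)phenyl]-3-hydroxy-3-[3-methoxy-4-(methoxymethoxy)phenyl]propan-1-one, via mono-allyl phenol 14 (not isolated)
Conditions: Pd(PPh3)4 (5 mol%), morpholine (6 equiv), THF, rt
Reagents that add atoms: none
Why: Tsuji–Trost-type Pd(0) deallylation (π-allyl formation with the acyl-activated phenoxide as leaving group, allyl trapped by morpholine) frees both phenols under near-neutral conditions that leave the β-hydroxy ketone, its stereocenter, MOM and prenyl groups intact.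

**Step 9**
Reactants: 15 the (3R)-triol
Product: 16 (2S)-5-hydroxy-7-methoxy-2-[3-methoxy-4-(methoxymethoxy)phenyl]-6,8-bis(3-methylbut-2-en-1-yl)chroman-4-one
Conditions: PPh3 (1.5 equiv), DIAD (1.5 equiv), toluene (0.02 M), −10 → 0 °C
Reagents that add atoms: none
Why: Intramolecular Mitsunobu etherification, in which the acidic ortho-acyl phenol displaces the benzylic oxyphosphonium in a 6-exo SN2 closure with inversion (3R → 2S); the two phenols are equivalent by symmetry and the second becomes the chelated 5-OH.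

**Step 10**
Reactants: 16 the (2S)-flavanone MOM ether
Product: 17 (2S)-5-hydroxy-2-(4-hydroxy-3-methoxyphenyl)-7-methoxy-6,8-bis(3-methylbut-2-en-1-yl)chroman-4-one (target)
Conditions: 3 M aq HCl, MeOH, rt → 40 °C; NaHCO3 quench
Reagents that add atoms: none
Why: Acid-catalysed acetal solvolysis removes the MOM group under conditions mild enough to avoid prenyl/5-OH chroman formation and to leave the configurationally acid-stable C2 center untouched.

**Compound list**
1 | 1-(2,6-dihydroxy-4-methoxyphenyl)ethan-1-one | CC(=O)c1c(O)cc(OC)cc1O | starting material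
2 | 1-[2-(allyloxy)-6-hydroxy-4-methoxyphenyl]ethan-1-one | CC(=O)c1c(O)cc(OC)cc1OCC=C | intermediate
3 | 1-[2,6-bis(allyloxy)-4-methoxyphenyl]ethan-1-one | CC(=O)c1c(OCC=C)cc(OC)cc1OCC=C | intermediate
4 | 1-[3-allyl-6-(allyloxy)-2-hydroxy-4-methoxyphenyl]ethan-1-one | CC(=O)c1c(O)c(CC=C)c(OC)cc1OCC=C | intermediate
5 | 1-(3,5-diallyl-2,6-dihydroxy-4-methoxyphenyl)ethan-1-one | CC(=O)c1c(O)c(CC=C)c(OC)c(CC=C)c1O | intermediate
6 | 1-[3-allyl-2,6-dihydroxy-4-methoxy-5-(3-methylbut-2-en-1-yl)phenyl]ethan-1-one | CC(=O)c1c(O)c(CC=C)c(OC)c(CC=C(C)C)c1O | intermediate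
7 | 1-[2,6-dihydroxy-4-methoxy-3,5-bis(3-methylbut-2-en-1-yl)phenyl]ethan-1-one | CC(=O)c1c(O)c(CC=C(C)C)c(OC)c(CC=C(C)C)c1O | intermediate
8 | 1-[2-(allyloxy)-6-hydroxy-4-methoxy-3,5-bis(3-methylbut-2-en-1-yl)phenyl]ethan-1-one | CC(=O)c1c(O)c(CC=C(C)C)c(OC)c(CC=C(C)C)c1OCC=C | intermediate
9 | 1-[2,6-bis(allyloxy)-4-methoxy-3,5-bis(3-methylbut-2-en-1-yl)phenyl]ethan-1-one | CC(=O)c1c(OCC=C)c(CC=C(C)C)c(OC)c(CC=C(C)C)c1OCC=C | intermediate
10 | methyl 4-hydroxy-3-methoxybenzoate (methyl vanillate) | COC(=O)c1ccc(O)c(OC)c1 | starting material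
11 | methyl 3-methoxy-4-(methoxymethoxy)benzoate | COCOc1ccc(C(=O)OC)cc1OC | intermediate
12 | 1-[2,6-bis(allyloxy)-4-methoxy-3,5-bis(3-methylbut-2-en-1-yl)phenyl]-3-[3-methoxy-4-(methoxymethoxy)phenyl]propane-1,3-dione | C=CCOc1c(CC=C(C)C)c(OC)c(CC=C(C)C)c(OCC=C)c1C(=O)CC(=O)c1ccc(OCOC)c(OC)c1 | intermediate
13 | (3R)-1-[2,6-bis(allyloxy)-4-methoxy-3,5-bis(3-methylbut-2-en-1-yl)phenyl]-3-hydroxy-3-[3-methoxy-4-(methoxymethoxy)phenyl]propan-1-one | C=CCOc1c(CC=C(C)C)c(OC)c(CC=C(C)C)c(OCC=C)c1C(=O)C[C@@H](O)c1ccc(OCOC)c(OC)c1 | intermediate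
14 | (3R)-1-[2-(allyloxy)-6-hydroxy-4-methoxy-3,5-bis(3-methylbut-2-en-1-yl)phenyl]-3-hydroxy-3-[3-methoxy-4-(methoxymethoxy)phenyl]propan-1-one | C=CCOc1c(CC=C(C)C)c(OC)c(CC=C(C)C)c(O)c1C(=O)C[C@@H](O)c1ccc(OCOC)c(OC)c1 | intermediate
15 | (3R)-1-[2,6-dihydroxy-4-methoxy-3,5-bis(3-methylbut-2-en-1-yl)phenyl]-3-hydroxy-3-[3-methoxy-4-(methoxymethoxy)phenyl]propan-1-one | COc1c(CC=C(C)C)c(O)c(C(=O)C[C@@H](O)c2ccc(OCOC)c(OC)c2)c(O)c1CC=C(C)C | intermediate
16 | (2S)-5-hydroxy-7-methoxy-2-[3-methoxy-4-(methoxymethoxy)phenyl]-6,8-bis(3-methylbut-2-en-1-yl)chroman-4-one | COCOc1ccc([C@@H]2CC(=O)c3c(O)c(CC=C(C)C)c(OC)c(CC=C(C)C)c3O2)cc1OC | intermediate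
17 | (2S)-5-hydroxy-2-(4-hydroxy-3-methoxyphenyl)-7-methoxy-6,8-bis(3-methylbut-2-en-1-yl)chroman-4-one | COc1cc([C@@H]2CC(=O)c3c(O)c(CC=C(C)C)c(OC)c(CC=C(C)C)c3O2)ccc1O | target

**Totals**
Total step count: 10. Longest linear sequence: 9 steps (steps 1–4, then 6–10, from 1); step 5 is the one-step convergent branch.

**Three steps most likely to fail**

Step 9 (Mitsunobu closure). The 4-alkoxy-substituted benzylic oxyphosphonium may ionise (loss of ee) or eliminate to the chalcone. The fallback sets out from 15 and comes back at 16, replacing stereospecific closure by resolution. Treat 15 with KOH in EtOH at rt to dehydrate it to (E)-1-[2,6-dihydroxy-4-methoxy-3,5-bis(3-methylbut-2-en-1-yl)phenyl]-3-[3-methoxy-4-(methoxymethoxy)phenyl]prop-2-en-1-one F1. Heat with NaOAc in EtOH so that oxa-Michael closure gives the racemic MOM-flavanone F2. Separate F2 on a preparative amylose-carbamate chiral SFC column into 16 and the (2R)-MOM-flavanone F3, which is re-racemised with catalytic DBU and recycled.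

Step 7 (transfer hydrogenation). The strongly chelated, electron-rich enolised diketone may reduce sluggishly or with lower ee. The fallback sets out from 9 and comes back at 13, building the carbinol by aldol condensation and asymmetric hydration instead. Claisen–Schmidt condensation of 9 (KOH, EtOH, rt) with 3-methoxy-4-(methoxymethoxy)benzaldehyde F4 (from commercial vanillin, MOMCl, i-Pr2NEt) gives the (E)-chalcone bis(allyl ether) F5. Cu(I)/Josiphos-catalysed asymmetric conjugate borylation with B2pin2 and MeOH, with the ligand antipode selected for the R product, gives the (3R)-β-pinacolboryl ketone F6. Its C–B bond is oxidised with retention by NaBO3·4H2O in THF/H2O to 13.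

Step 2 (double Claisen at 200 °C). Abnormal Claisen products or cyclisation of the ortho-allyl phenols to dihydrobenzofurans could lower the yield. The fallback sets out from 1 and comes back at 7: direct double C-prenylation of the phloroglucinol-type phenoxide of 1 with prenyl bromide (CC(C)=CCBr) in 10% aq KOH at 0 °C. This is lower-yielding (O- and mono-alkylated by-products must be separated) but replaces steps 1–3 and makes no new compound.

**Further compounds**
F1 | step 9 | (E)-1-[2,6-dihydroxy-4-methoxy-3,5-bis(3-methylbut-2-en-1-yl)phenyl]-3-[3-methoxy-4-(methoxymethoxy)phenyl]prop-2-en-1-one | COc1c(CC=C(C)C)c(O)c(C(=O)/C=C/c2ccc(OCOC)c(OC)c2)c(O)c1CC=C(C)C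
F2 | step 9 | racemic 5-hydroxy-7-methoxy-2-[3-methoxy-4-(methoxymethoxy)phenyl]-6,8-bis(3-methylbut-2-en-1-yl)chroman-4-one | COCOc1ccc(C2CC(=O)c3c(O)c(CC=C(C)C)c(OC)c(CC=C(C)C)c3O2)cc1OC
F3 | step 9 | (2R)-5-hydroxy-7-methoxy-2-[3-methoxy-4-(methoxymethoxy)phenyl]-6,8-bis(3-methylbut-2-en-1-yl)chroman-4-one | COCOc1ccc([C@H]2CC(=O)c3c(O)c(CC=C(C)C)c(OC)c(CC=C(C)C)c3O2)cc1OC
F4 | step 7 | 3-methoxy-4-(methoxymethoxy)benzaldehyde | COCOc1ccc(C=O)cc1OC
F5 | step 7 | (E)-1-[2,6-bis(allyloxy)-4-methoxy-3,5-bis(3-methylbut-2-en-1-yl)phenyl]-3-[3-methoxy-4-(methoxymethoxy)phenyl]prop-2-en-1-one | C=CCOc1c(CC=C(C)C)c(OC)c(CC=C(C)C)c(OCC=C)c1C(=O)/C=C/c1ccc(OCOC)c(OC)c1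
F6 | step 7 | (3R)-1-[2,6-bis(allyloxy)-4-methoxy-3,5-bis(3-methylbut-2-en-1-yl)phenyl]-3-[3-methoxy-4-(methoxymethoxy)phenyl]-3-(4,4,5,5-tetramethyl-1,3,2-dioxaborolan-2-yl)propan-1-one | C=CCOc1c(CC=C(C)C)c(OC)c(CC=C(C)C)c(OCC=C)c1C(=O)C[C@@H](B1OC(C)(C)C(C)(C)O1)c1ccc(OCOC)c(OC)c1
F0 | step 2 | none | none
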